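All runs are simulated for substances that don't exist; the scatter is artificial.

One J holds one L, so I can keep books on L and ask what each equivalent of it buys.

| setting | larch | ash | midnight | noon | winter | autumn |
|---|---|---|---|---|---|---|
| Q | 0.034 M | 0.068 M | 0.034 M | 0.034 M (fed, over 2.00 min) | 0.034 M | 0.034 M |
| L | 1 equiv | 1 equiv | 1.00 equiv | 1.00 equiv | 1.00 equiv | 1.00 equiv |
| remark | run made earlier | run made earlier | a closed flask charged with all of it at once and left for 2.5 min | all but Q at the start; Q goes in evenly over 2.00 min, the run ends at 2.5 min | a single well-mixed tank run continuously and read at steady state, 2.5 min in it on average | a single well-mixed tank run continuously and read at steady state, 25.0 min in it on average |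
| time |  |  | 2.5 min | 2.5 min |  |  |

larch run (percent of the Q charged)

| time / min | J / % |
|---|---|
| 0.333 | 27.5 |
| 0.667 | 34.1 |
| 1.00 | 36.5 |
| 1.33 | 37.4 |
| 2.00 | 37.4 |
| 2.50 | 38.1 |

ash run (percent of the Q charged)

| time / s | J / % |
|---|---|
| 10.0 | 28.0 |
| 12.0 | 29.6 |
| 20.0 | 33.7 |
| 25.0 | 36.2 |
| 30.0 | 36.6 |
| 40.0 | 37.7 |
| 50.0 | 37.9 |

(each reading ± 0.5 percentage points)

- the stated concentrations are those of everything mixed, before any reaction; amounts are the same in each set-up
- the feed brings no volume worth counting
- the earlier runs were made in a closed, stirred flask

* the set-up with the highest amount of J at the outlet or at the end, in percent of the Q put in ("none" if the first two lie within 2 percentage points) (midnight / noon / winter / autumn / none)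
* amount of J at the outlet or at the end, in percent of the Q put in, midnight
* amount of J at the outlet or at the end, in percent of the Q put in, noon
* amount of J at the outlet or at the end, in percent of the Q put in, winter
* amount of J at the outlet or at the end, in percent of the Q put in, autumn

Larch opens the books. Its charge is 1 equiv of L, and its last reading, at 2.50 min, is J 38.1%. From 1.33 min on, larch moves by 0.7 percentage points, which is close to the scatter of 0.5 points. Ash, at twice the concentration, reads 33.7% at 20.0 s. Larch reads 34.1% at twice that time. So at these two points the runs match on concentration times time, as second-order steps do.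

Now the entries. Larch spent at most its charge, so its yield is at least 0.381. This w, the J standing per equivalent of L spent, is what I carry. The other 0.619 of the equivalent is booked outside J, and a second addition to J is one place for it. J is the one species read, so I can't split that entry further. For larch I take the charge as spent, so w stands at that floor, and the books close with J equal to w times the L spent.

Midnight repeats larch, so I book 38.1%. The last Q of noon enters 0.500 min before the end, less than the 0.667 min at which larch still reads 34.1%. So I book noon under midnight. I book the two tanks under midnight too, without a figure of my own.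

The forecast names midnight, with 38%, 31.5%, 26.3% and 25.4% for midnight, noon, winter and autumn: “The closed flask wins”.

The simulation gives midnight as best, with 37.4%, 34.0%, 27.8% and 18.0% in the same order.

    L + Z → G + D (k = 0.590 M⁻¹ s⁻¹)
    Q + L → Z + D (k = 0.890 M⁻¹ s⁻¹)
    L + J → G + D (k = 0.0750 M⁻¹ s⁻¹)
    Q + D → E (k = 0.130 M⁻¹ s⁻¹)
    Q + L ⇌ J + D (K = 39.0, k = 0.960 M⁻¹ s⁻¹)

At 2.50 min midnight keeps 5.38% of its L, less than its Q at 10.6%, so L is the limiting reagent there. Midnight's w is 0.395, and noon's is 0.385. The neighbour is noon with 0.400 equiv of L, and it keeps 2.55% of that charge at 2.50 min. Larch's w books it 14.9% of J. That flask reads J 18.1%, which is 0.464 per equivalent spent, with 57% of its Q left.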